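**Retrosynthetic overview**

1. Target 25 ← global desilylation ← Suzuki–Miyaura union, at the central C–C single bond of the diene, of (E)-alkenylboronate 14 (oxolane half) with (E)-iodoalkenyl isocoumarin 23; each alkenyl unit comes from an aldehyde by chromium-mediated olefination.
2. Oxolane (O1, C2 dienyl, C3 OH, C4 H2, C5 HMe): C3 carbinol ← ketone 8 ← rhodium-carbene C–H insertion of the open-chain diazoketone 7 into the OCH2 of a plain O-ethyl group, which forms C4–C5, closes the ring and sets C5.
3. Enabling feature: C5 sits on ring oxygen O1 (its C–H is an activated ether α-C–H) and C4 sits next to carbinol carbon C3 (a ketone there carries C4 as a diazo carbon); the two are 1,5-related through O1–C2–C3.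
4. Chiral pool: methyl L-glycerate supplies C2 with its configuration, its ester carbon becomes C3 and its CH2OH carbon becomes the first diene carbon; the ethyl ether supplies C5 and the methyl group.
5. Ring order: benzene ring bought (methyl orsellinate, chlorinated first); oxolane ring in step 6; pyranone ring of the isocoumarin in step 15 by lateral acylation and enol-lactonisation; the halves are joined last.

Key step: step 6

Remark: compounds 1, 15 and 18 and all reagents are taken as commercial; diazomethane is used as a freshly prepared ethereal solution and LiN(i-Pr)2 as a commercial solution.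

**Route**

Step 1
Reactants: 1 methyl (4S)-2,2-dimethyl-1,3-dioxolane-4-carboxylate
Product: 2 methyl (2S)-2,3-dihydroxypropanoate
Conditions: p-TsOH·H2O (cat.), MeOH, rt
Reagents that add atoms: none
Why: Acid-catalysed transacetalisation in methanol (acetonide methanolysis) should free the diol without touching the ester or the stereocentre.

Step 2
Reactants: 2 methyl (2S)-2,3-dihydroxypropanoate
Product: 3 methyl (2S)-3-{[tert-butyl(diphenyl)silyl]oxy}-2-hydroxypropanoate
Conditions: TBDPSCl, imidazole, CH2Cl2, 0 °C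
Reagents that add atoms: tert-butyl(chloro)diphenylsilane (TBDPSCl), CC(C)(C)[Si](Cl)(c1ccccc1)c1ccccc1
Why: Silyl ether formation with the bulky chlorosilane should be selective for the primary hydroxyl over the hindered, ester-deactivated secondary one.

Step 3
Reactants: 3 methyl (2S)-3-{[tert-butyl(diphenyl)silyl]oxy}-2-hydroxypropanoate
Product: 4 methyl (2S)-3-{[tert-butyl(diphenyl)silyl]oxy}-2-ethoxypropanoate
Conditions: EtI, Ag2O, 4 Å molecular sieves, Et2O, rt to 35 °C, dark
Reagents that add atoms: iodoethane, CCI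
Why: Purdie-type O-alkylation with Ag2O is essentially neutral, so the α-hydroxy ester should be ethylated without enolisation of the stereocentre or silyl migration.

Step 4
Reactants: 4 methyl (2S)-3-{[tert-butyl(diphenyl)silyl]oxy}-2-ethoxypropanoate
Product: 5 (2S)-3-{[tert-butyl(diphenyl)silyl]oxy}-2-ethoxypropanoic acid
Conditions: LiOH·H2O, THF/H2O, 0 °C; then 1 M HCl to pH 3
Reagents that add atoms: lithium hydroxide, [Li+].[OH-]
Why: Cold saponification of the methyl ester should give the acid without β-elimination or epimerisation.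

Step 5
Reactants: 5 (2S)-3-{[tert-butyl(diphenyl)silyl]oxy}-2-ethoxypropanoic acid
Product: 7 (3S)-4-{[tert-butyl(diphenyl)silyl]oxy}-1-diazo-3-ethoxybutan-2-one, via mixed anhydride 6 (not isolated)
Conditions: i-BuOCOCl, N-methylmorpholine, THF, −20 °C; then CH2N2 (Et2O solution), 0 °C to rt
Reagents that add atoms: diazomethane, C=[N+]=[N-]
Why: Acylation of diazomethane by the isobutyl carbonic mixed anhydride (first half of an Arndt–Eistert sequence) should give the α-diazoketone without an acidic acid chloride stage that could racemise the α-alkoxy centre.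

Step 6
Reactants: 7 (3S)-4-{[tert-butyl(diphenyl)silyl]oxy}-1-diazo-3-ethoxybutan-2-one
Product: 8 (2S,5R)-2-({[tert-butyl(diphenyl)silyl]oxy}methyl)-5-methyloxolan-3-one
Conditions: Rh2(OAc)4 (1 mol %), CH2Cl2, rt, slow addition of 7 at high dilution
Reagents that add atoms: none
Why: Rh2(OAc)4 expels N2 from 7, and the electrophilic dirhodium carbene at the former diazo carbon inserts in one concerted, three-centre event into a C–H bond of the OCH2 group of the ethyl ether, the most hydridic C–H in the molecule because of the adjacent oxygen lone pair. The closest known reaction type is the dirhodium tetracarboxylate catalysed intramolecular C–H insertion of α-alkoxy-α'-diazoketones next to ether oxygen, which gives 3(2H)-furanones. The oxolane closes in the 1,5 mode (carbene carbon, C=O carbon, C2, O1, ether CH2), since 1,4 insertion into CH2OSi would give a cyclobutanone and 1,6 insertion would have to use the unactivated CH3. The new stereocentre C5 is controlled by the glycerate-derived centre C2: in the chair-like six-centre transition state the CH2OSi group and the methyl group should both sit pseudo-equatorial, which places them cis (2S,5R), and C2 itself is not touched. The step needs C–H insertion to win over oxonium ylide formation; the ethoxy oxygen could only give a strained four-membered ylide, and the oxygen of the CH2O–Si group, which could give a five-membered ylide, is made a poor donor by the bulky tert-butyldiphenylsilyl group, while slow addition suppresses carbene dimerisation.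

Step 7
Reactants: 8 (2S,5R)-2-({[tert-butyl(diphenyl)silyl]oxy}methyl)-5-methyloxolan-3-one
Product: 9 (2S,3S,5R)-2-({[tert-butyl(diphenyl)silyl]oxy}methyl)-5-methyloxolan-3-ol
Conditions: LiBH(s-Bu)3 (L-Selectride), THF, −78 °C; then H2O
Reagents that add atoms: none
Why: In this substrate-controlled ketone reduction the bulky hydride should attack the face opposite to the cis 2- and 5-substituents, which places the new hydroxyl cis to both and sets C3 as S.

Step 8
Reactants: 9 (2S,3S,5R)-2-({[tert-butyl(diphenyl)silyl]oxy}methyl)-5-methyloxolan-3-ol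
Product: 10 (2S,3S,5R)-2-(hydroxymethyl)-5-methyloxolan-3-ol
Conditions: TBAF, THF, 0 °C to rt
Reagents that add atoms: none
Why: Fluoride-mediated silyl ether cleavage should free the primary alcohol cleanly.

Step 9
Reactants: 10 (2S,3S,5R)-2-(hydroxymethyl)-5-methyloxolan-3-ol
Product: 11 (2S,3S,5R)-5-methyl-3-(triethylsilyloxy)-2-[(triethylsilyloxy)methyl]oxolane
Conditions: TESCl, imidazole, DMAP (cat.), CH2Cl2, 0 °C to rt
Reagents that add atoms: chlorotriethylsilane (TESCl), CC[Si](Cl)(CC)CC
Why: Standard silyl ether formation at both hydroxyls sets up the selective oxidation of the primary position.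

Step 10
Reactants: 11 (2S,3S,5R)-5-methyl-3-(triethylsilyloxy)-2-[(triethylsilyloxy)methyl]oxolane
Product: 13 (2R,3S,5R)-5-methyl-3-(triethylsilyloxy)oxolane-2-carbaldehyde, via alkoxysulfonium salt 12 (not isolated)
Conditions: (COCl)2, DMSO, CH2Cl2, −78 to −30 °C; then Et3N, −78 to 0 °C; used crude
Reagents that add atoms: none
Why: Under Swern conditions a primary triethylsilyl ether is converted through its alkoxysulfonium salt directly into the aldehyde while the more hindered secondary triethylsilyl ether should stay, and the cold work-up should keep the α-alkoxy centre intact.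

Step 11
Reactants: 13 (2R,3S,5R)-5-methyl-3-(triethylsilyloxy)oxolane-2-carbaldehyde
Product: 14 2-{(E)-2-[(2S,3S,5R)-5-methyl-3-(triethylsilyloxy)oxolan-2-yl]ethenyl}-4,4,5,5-tetramethyl-1,3,2-dioxaborolane
Conditions: CrCl2, LiI, Cl2CHBpin, THF, rt
Reagents that add atoms: 2-(dichloromethyl)-4,4,5,5-tetramethyl-1,3,2-dioxaborolane, ClC(Cl)B1OC(C)(C)C(C)(C)O1
Why: The boron variant of the Takai olefination (geminal dichromium reagent) should give the (E)-alkenylboronate under non-basic conditions that do not epimerise the aldehyde.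

Step 12
Reactants: 15 methyl 2,4-dihydroxy-6-methylbenzoate
Product: 16 methyl 3-chloro-4,6-dihydroxy-2-methylbenzoate
Conditions: SO2Cl2 (1 equiv), Et2O, 0 °C to rt
Reagents that add atoms: sulfuryl chloride, O=S(=O)(Cl)Cl
Why: Electrophilic aromatic chlorination should go to the position next to the methyl group, which is para to the ester-chelated hydroxyl and ortho to the free one, as it does with the analogous orcyl aldehyde.

Step 13
Reactants: 16 methyl 3-chloro-4,6-dihydroxy-2-methylbenzoate
Product: 17 methyl 3-chloro-4,6-bis(methoxymethoxy)-2-methylbenzoate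
Conditions: NaH, MOMCl, DMF, 0 °C to rt
Reagents that add atoms: chloromethyl methyl ether, COCCl
Why: Williamson etherification of both phenoxides installs base-stable acetal groups that survive the lithiation.

Step 14
Reactants: 17 methyl 3-chloro-4,6-bis(methoxymethoxy)-2-methylbenzoate, 18 ethyl 2,2-diethoxyacetate
Product: 20 methyl 3-chloro-2-(3,3-diethoxy-2-oxopropyl)-4,6-bis(methoxymethoxy)benzoate, via benzylic lithium species 19 (not isolated)
Conditions: LiN(i-Pr)2 (2.2 equiv), THF, −78 °C; then 18, −78 to −40 °C; AcOH quench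
Reagents that add atoms: none
Why: Lateral lithiation of the o-toluate gives an ester-stabilised benzylic anion that should be acylated by the non-enolisable ester 18 (Claisen-type acylation), the second equivalent of base holding the product as its enolate.

Step 15
Reactants: 20 methyl 3-chloro-2-(3,3-diethoxy-2-oxopropyl)-4,6-bis(methoxymethoxy)benzoate
Product: 21 5-chloro-6,8-dihydroxy-1-oxo-1H-isochromene-3-carbaldehyde
Conditions: 3 M HCl (aq), THF, 60 °C
Reagents that add atoms: water, O
Why: Aqueous acid should remove both MOM ethers, hydrolyse the acetal and drive enol-lactonisation of the ketone onto the neighbouring ester, the conjugated isocoumarin being the thermodynamic sink.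

Step 16
Reactants: 21 5-chloro-6,8-dihydroxy-1-oxo-1H-isochromene-3-carbaldehyde
Product: 22 5-chloro-1-oxo-6,8-bis{[tri(propan-2-yl)silyl]oxy}-1H-isochromene-3-carbaldehyde
Conditions: TIPSOTf, 2,6-lutidine, CH2Cl2, 0 °C
Reagents that add atoms: triisopropylsilyl trifluoromethanesulfonate, CC(C)[Si](OS(=O)(=O)C(F)(F)F)(C(C)C)C(C)C
Why: Silyl triflate with a hindered base should silylate both phenols, the hydrogen-bonded one included, so that no acidic OH consumes the chromium reagent of the next step.

Step 17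
Reactants: 22 5-chloro-1-oxo-6,8-bis{[tri(propan-2-yl)silyl]oxy}-1H-isochromene-3-carbaldehyde
Product: 23 5-chloro-3-[(E)-2-iodoethenyl]-6,8-bis{[tri(propan-2-yl)silyl]oxy}-1H-isochromen-1-one
Conditions: CrCl2, CHI3, THF, 0 °C to rt
Reagents that add atoms: iodoform, IC(I)I
Why: Takai iodo-olefination of this non-enolisable, conjugated aldehyde should give the (E)-alkenyl iodide and leave the lactone and the aryl chloride alone.

Step 18
Reactants: 14 2-{(E)-2-[(2S,3S,5R)-5-methyl-3-(triethylsilyloxy)oxolan-2-yl]ethenyl}-4,4,5,5-tetramethyl-1,3,2-dioxaborolane, 23 5-chloro-3-[(E)-2-iodoethenyl]-6,8-bis{[tri(propan-2-yl)silyl]oxy}-1H-isochromen-1-one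
Product: 24 5-chloro-3-{(1E,3E)-4-[(2S,3S,5R)-5-methyl-3-(triethylsilyloxy)oxolan-2-yl]buta-1,3-dien-1-yl}-6,8-bis{[tri(propan-2-yl)silyl]oxy}-1H-isochromen-1-one
Conditions: Pd(dppf)Cl2 (cat.), K3PO4 (aq), THF, rt, degassed, dark
Reagents that add atoms: none
Why: Suzuki–Miyaura coupling of an (E)-alkenylboronate with an (E)-alkenyl iodide proceeds with retention at both partners and should give the E,E-diene, the hindered aryl chloride being inert to zerovalent palladium at room temperature.

Step 19
Reactants: 24 5-chloro-3-{(1E,3E)-4-[(2S,3S,5R)-5-methyl-3-(triethylsilyloxy)oxolan-2-yl]buta-1,3-dien-1-yl}-6,8-bis{[tri(propan-2-yl)silyl]oxy}-1H-isochromen-1-one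
Product: 25 5-chloro-6,8-dihydroxy-3-{(1E,3E)-4-[(2S,3S,5R)-3-hydroxy-5-methyloxolan-2-yl]buta-1,3-dien-1-yl}-1H-isochromen-1-one
Conditions: TBAF, AcOH, THF, 0 °C to rt, dark
Reagents that add atoms: none
Why: Buffered fluoride (global desilylation) should remove the two aryl silyl ethers and the secondary triethylsilyl ether without acid or strong base that could open the lactone or ionise the dienylic ring ether.

**Compound list**

1 | methyl (4S)-2,2-dimethyl-1,3-dioxolane-4-carboxylate | COC(=O)[C@@H]1COC(C)(C)O1 | starting material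
2 | methyl (2S)-2,3-dihydroxypropanoate | COC(=O)[C@H](CO)O | intermediate
3 | methyl (2S)-3-{[tert-butyl(diphenyl)silyl]oxy}-2-hydroxypropanoate | COC(=O)[C@H](CO[Si](c1ccccc1)(c1ccccc1)C(C)(C)C)O | intermediate
4 | methyl (2S)-3-{[tert-butyl(diphenyl)silyl]oxy}-2-ethoxypropanoate | COC(=O)[C@H](CO[Si](c1ccccc1)(c1ccccc1)C(C)(C)C)OCC | intermediate
5 | (2S)-3-{[tert-butyl(diphenyl)silyl]oxy}-2-ethoxypropanoic acid | OC(=O)[C@H](CO[Si](c1ccccc1)(c1ccccc1)C(C)(C)C)OCC | intermediate
6 | isobutyl carbonic mixed anhydride of acid 5 | CC(C)COC(=O)OC(=O)[C@H](CO[Si](c1ccccc1)(c1ccccc1)C(C)(C)C)OCC | intermediate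
7 | (3S)-4-{[tert-butyl(diphenyl)silyl]oxy}-1-diazo-3-ethoxybutan-2-one | [N-]=[N+]=CC(=O)[C@H](CO[Si](c1ccccc1)(c1ccccc1)C(C)(C)C)OCC | intermediate
8 | (2S,5R)-2-({[tert-butyl(diphenyl)silyl]oxy}methyl)-5-methyloxolan-3-one (2,5-cis) | C[C@@H]1CC(=O)[C@H](CO[Si](c2ccccc2)(c2ccccc2)C(C)(C)C)O1 | intermediate
9 | (2S,3S,5R)-2-({[tert-butyl(diphenyl)silyl]oxy}methyl)-5-methyloxolan-3-ol (all-cis) | C[C@@H]1C[C@H](O)[C@H](CO[Si](c2ccccc2)(c2ccccc2)C(C)(C)C)O1 | intermediate
10 | (2S,3S,5R)-2-(hydroxymethyl)-5-methyloxolan-3-ol | C[C@@H]1C[C@H](O)[C@H](CO)O1 | intermediate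
11 | (2S,3S,5R)-5-methyl-3-(triethylsilyloxy)-2-[(triethylsilyloxy)methyl]oxolane | C[C@@H]1C[C@H](O[Si](CC)(CC)CC)[C@H](CO[Si](CC)(CC)CC)O1 | intermediate
12 | dimethyl{[(2S,3S,5R)-5-methyl-3-(triethylsilyloxy)oxolan-2-yl]methoxy}sulfonium chloride | C[C@@H]1C[C@H](O[Si](CC)(CC)CC)[C@H](CO[S+](C)C)O1.[Cl-] | intermediate
13 | (2R,3S,5R)-5-methyl-3-(triethylsilyloxy)oxolane-2-carbaldehyde | C[C@@H]1C[C@H](O[Si](CC)(CC)CC)[C@H](C=O)O1 | intermediate
14 | 2-{(E)-2-[(2S,3S,5R)-5-methyl-3-(triethylsilyloxy)oxolan-2-yl]ethenyl}-4,4,5,5-tetramethyl-1,3,2-dioxaborolane | C[C@@H]1C[C@H](O[Si](CC)(CC)CC)[C@H](/C=C/B2OC(C)(C)C(C)(C)O2)O1 | intermediate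
15 | methyl 2,4-dihydroxy-6-methylbenzoate (methyl orsellinate) | COC(=O)c1c(C)cc(O)cc1O | starting material
16 | methyl 3-chloro-4,6-dihydroxy-2-methylbenzoate | COC(=O)c1c(C)c(Cl)c(O)cc1O | intermediate
17 | methyl 3-chloro-4,6-bis(methoxymethoxy)-2-methylbenzoate | COCOc1cc(OCOC)c(C(=O)OC)c(C)c1Cl | intermediate
18 | ethyl 2,2-diethoxyacetate | CCOC(=O)C(OCC)OCC | starting material
19 | {[2-chloro-6-(methoxycarbonyl)-3,5-bis(methoxymethoxy)phenyl]methyl}lithium | [Li]Cc1c(Cl)c(OCOC)cc(OCOC)c1C(=O)OC | intermediate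
20 | methyl 3-chloro-2-(3,3-diethoxy-2-oxopropyl)-4,6-bis(methoxymethoxy)benzoate | CCOC(OCC)C(=O)Cc1c(Cl)c(OCOC)cc(OCOC)c1C(=O)OC | intermediate
21 | 5-chloro-6,8-dihydroxy-1-oxo-1H-isochromene-3-carbaldehyde | O=Cc1cc2c(Cl)c(O)cc(O)c2c(=O)o1 | intermediate
22 | 5-chloro-1-oxo-6,8-bis{[tri(propan-2-yl)silyl]oxy}-1H-isochromene-3-carbaldehyde | O=Cc1cc2c(Cl)c(O[Si](C(C)C)(C(C)C)C(C)C)cc(O[Si](C(C)C)(C(C)C)C(C)C)c2c(=O)o1 | intermediate
23 | 5-chloro-3-[(E)-2-iodoethenyl]-6,8-bis{[tri(propan-2-yl)silyl]oxy}-1H-isochromen-1-one | I/C=C/c1cc2c(Cl)c(O[Si](C(C)C)(C(C)C)C(C)C)cc(O[Si](C(C)C)(C(C)C)C(C)C)c2c(=O)o1 | intermediate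
24 | 5-chloro-3-{(1E,3E)-4-[(2S,3S,5R)-5-methyl-3-(triethylsilyloxy)oxolan-2-yl]buta-1,3-dien-1-yl}-6,8-bis{[tri(propan-2-yl)silyl]oxy}-1H-isochromen-1-one | C[C@@H]1C[C@H](O[Si](CC)(CC)CC)[C@H](/C=C/C=C/c2cc3c(Cl)c(O[Si](C(C)C)(C(C)C)C(C)C)cc(O[Si](C(C)C)(C(C)C)C(C)C)c3c(=O)o2)O1 | intermediate
25 | 5-chloro-6,8-dihydroxy-3-{(1E,3E)-4-[(2S,3S,5R)-3-hydroxy-5-methyloxolan-2-yl]buta-1,3-dien-1-yl}-1H-isochromen-1-one | C[C@@H]1C[C@H](O)[C@H](/C=C/C=C/c2cc3c(Cl)c(O)cc(O)c3c(=O)o2)O1 | target

**Step count and risks**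

Total step count: 19. Longest linear sequence: 13 steps (steps 1 to 11, then 18 and 19).

Steps most likely to fail:

Step 6. The carbene may be diverted by attack on the silyl ether oxygen (five-membered oxonium ylide followed by silyl shift) or by dimerisation, or the facial control at C5 may be poor. The fallback sets out from 3 and comes back at 8, and forms the same CH2–CHMe bond by a Petasis–Ferrier rearrangement. Compound 3 would be saponified (LiOH, THF/H2O) to (2S)-3-{[tert-butyl(diphenyl)silyl]oxy}-2-hydroxypropanoic acid F1. Condensation with acetaldehyde (BF3·OEt2, Et2O, −20 °C) should give the cis dioxolanone (2S,5S)-5-({[tert-butyl(diphenyl)silyl]oxy}methyl)-2-methyl-1,3-dioxolan-4-one F2. Carbonyl methylenation with Cp2TiMe2 (toluene, 65 °C) should give the enol acetal (2S,4S)-4-({[tert-butyl(diphenyl)silyl]oxy}methyl)-2-methyl-5-methylidene-1,3-dioxolane F3. Me2AlCl (CH2Cl2, −78 °C) should then ionise the acetal to an aluminium enolate and oxocarbenium pair that recloses by an aldol-type step to the 2,5-cis ketone 8.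

Step 15. The unmasked 1,2-ketoaldehyde may hydrate or self-condense faster than the enol lactonises, or lactonisation of the chelated salicylate ester may stall. The fallback sets out from 17 and comes back at 22, and keeps the aldehyde oxidation level out of the cyclisation. Compound 17 would be lithiated as in step 14 and acylated with N-methoxy-N-methylacetamide to give methyl 3-chloro-4,6-bis(methoxymethoxy)-2-(2-oxopropyl)benzoate F4. Aqueous HCl in THF at 60 °C should close the lactone and remove the MOM groups to give 5-chloro-6,8-dihydroxy-3-methyl-1H-isochromen-1-one F5. TIPSOTf and 2,6-lutidine should give 5-chloro-3-methyl-6,8-bis{[tri(propan-2-yl)silyl]oxy}-1H-isochromen-1-one F6. Riley oxidation of the 3-methyl group with SeO2 (1,4-dioxane, reflux) should then give aldehyde 22.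

Step 18. Aqueous base may hydrolyse the aryl silyl ethers, protodeboronate 14 or isomerise the iodoalkene before transmetalation. The fallback sets out from 13 and comes back at 24, and replaces boron by tin so that the coupling runs under neutral conditions. The tin variant of the Takai olefination (Bu3SnCHBr2, CrCl2, LiI, THF/DMF, rt) on 13 should give tributyl{(E)-2-[(2S,3S,5R)-5-methyl-3-(triethylsilyloxy)oxolan-2-yl]ethenyl}stannane F7. Stille coupling of F7 with 23 (Pd2(dba)3, AsPh3, NMP, rt) should give 24.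

Further compounds
F1 | step 6 | (2S)-3-{[tert-butyl(diphenyl)silyl]oxy}-2-hydroxypropanoic acid | OC(=O)[C@H](CO[Si](c1ccccc1)(c1ccccc1)C(C)(C)C)O
F2 | step 6 | (2S,5S)-5-({[tert-butyl(diphenyl)silyl]oxy}methyl)-2-methyl-1,3-dioxolan-4-one | C[C@@H]1OC(=O)[C@H](CO[Si](c2ccccc2)(c2ccccc2)C(C)(C)C)O1
F3 | step 6 | (2S,4S)-4-({[tert-butyl(diphenyl)silyl]oxy}methyl)-2-methyl-5-methylidene-1,3-dioxolane | C[C@@H]1OC(=C)[C@H](CO[Si](c2ccccc2)(c2ccccc2)C(C)(C)C)O1
F4 | step 15 | methyl 3-chloro-4,6-bis(methoxymethoxy)-2-(2-oxopropyl)benzoate | CC(=O)Cc1c(Cl)c(OCOC)cc(OCOC)c1C(=O)OC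
F5 | step 15 | 5-chloro-6,8-dihydroxy-3-methyl-1H-isochromen-1-one | Cc1cc2c(Cl)c(O)cc(O)c2c(=O)o1
F6 | step 15 | 5-chloro-3-methyl-6,8-bis{[tri(propan-2-yl)silyl]oxy}-1H-isochromen-1-one | Cc1cc2c(Cl)c(O[Si](C(C)C)(C(C)C)C(C)C)cc(O[Si](C(C)C)(C(C)C)C(C)C)c2c(=O)o1
F7 | step 18 | tributyl{(E)-2-[(2S,3S,5R)-5-methyl-3-(triethylsilyloxy)oxolan-2-yl]ethenyl}stannane | C[C@@H]1C[C@H](O[Si](CC)(CC)CC)[C@H](/C=C/[Sn](CCCC)(CCCC)CCCC)O1
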